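**Strategy.** The target is amentoflavone with a prenyl ether on O7'' of the C8''-linked unit (flavone 2). The plan dismantles ring B of flavone 1. Its 1,3,4-pattern (C1' bonded to chromone C2, C3' bonded to C8'', C4' bearing oxygen) is the imprint of a 2-siloxy-3-arylbutadiene and a 2-ethynylchromone. One (4+2) cycloaddition forges C1'–C2' and C5'–C6', closes ring B as a cyclohexa-1,4-diene and unites two finished halves, so crowded C8'' never enters an arene–arene coupling. The precursors are a tert-butyldimethylsilyl dienol ether grown on 8-iodinated apigenin and a 2-ethynyl-5,7-disiloxychromone. All lasting phenol protection is silyl, so fluoride alone finishes the synthesis and the acid-sensitive aryl prenyl ether never meets acid.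

Key step: step 11

Remarks
- Locants: unprimed and single-primed numbers belong to flavone 1 (rings A and C, linking ring B). Double- and triple-primed numbers belong to flavone 2, with triple primes for its 4-hydroxyphenyl ring. Monomeric intermediates carry ordinary flavone numbering. TIPS = triisopropylsilyl, TBS = tert-butyldimethylsilyl, Bn = benzyl.
- Assumption: the target string holds no stereocentre and defines no configuration at the C3'–C8'' axis, so the axis is left uncontrolled.
- O7'' carries benzyl as a placeholder until ring B is aromatic. A prenyl ether would not survive N-iodosuccinimide, DDQ or prolonged heating.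

Step 1
Reactants: 1 apigenin
Product: 2 7-O-benzylapigenin (7-benzyloxy-5-hydroxy-2-(4-hydroxyphenyl)chromen-4-one)
Conditions: BnBr (1.05 equiv), K2CO3 (1.1 equiv), DMF, rt
Reagents that add atoms: benzyl bromide, BrCc1ccccc1
Why: Williamson etherification under limiting base should go to O7, because the 7-OH (para to C4=O) is the most acidic phenol, the 5-OH is tied up in a hydrogen bond to C4=O and the 4'-OH is less acidic.

Step 2
Reactants: 2 7-O-benzylapigenin
Product: 3 7-benzyloxy-5-(triisopropylsilyloxy)-2-[4-(triisopropylsilyloxy)phenyl]chromen-4-one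
Conditions: TIPSOTf (2.5 equiv), 2,6-lutidine (3.5 equiv), CH2Cl2, 0 °C to rt
Reagents that add atoms: triisopropylsilyl triflate, CC(C)[Si](OS(=O)(=O)C(F)(F)F)(C(C)C)C(C)C
Why: Silylation with a silyl triflate is strong enough to cap the chelated 5-OH as well as the 4'-OH, and aryl TIPS ethers tolerate the later neutral, oxidative and reductive steps yet fall to fluoride.

Step 3
Reactants: 3 bis-TIPS 7-O-benzylapigenin
Product: 4 7-benzyloxy-8-iodo-5-(triisopropylsilyloxy)-2-[4-(triisopropylsilyloxy)phenyl]chromen-4-one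
Conditions: NIS (1.1 equiv), TFA (cat.), MeCN–CH2Cl2, 0 °C to rt, dark
Reagents that add atoms: N-iodosuccinimide, O=C1CCC(=O)N1I
Why: This is an electrophilic aromatic iodination, in which 5,7-dioxygenated flavones with O5 capped react at C8; here C6 is also walled in by OTIPS and OBn, and the 4-siloxyphenyl ring is deactivated by the pyrone.

Step 4
Reactants: 5 but-3-yn-2-one
Product: 6 3-(tributylstannyl)but-3-en-2-one
Conditions: Bu3SnH (1.05 equiv, slow addition), Pd(PPh3)4 (2 mol %), THF, 0 °C; filtration through neutral alumina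
Reagents that add atoms: tributyltin hydride, CCCC[SnH](CCCC)CCCC
Why: Hydrostannation catalysed by zerovalent palladium adds H and Sn syn across the ynone, with hydrogen going to the terminal carbon and tin to the carbon next to the carbonyl, as is usual for acceptor alkynes.

Step 5
Reactants: 4 8-iodoflavone; 6 3-(tributylstannyl)but-3-en-2-one
Product: 7 7-benzyloxy-8-(3-oxobut-1-en-2-yl)-5-(triisopropylsilyloxy)-2-[4-(triisopropylsilyloxy)phenyl]chromen-4-one
Conditions: 6 (1.5 equiv), Pd2(dba)3 (5 mol %), AsPh3 (20 mol %), CuI (20 mol %), DMF, 50 °C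
Reagents that add atoms: none
Why: In this Stille coupling AsPh3 and CuI speed up transmetalation of the 1,1-disubstituted vinylstannane and so hold back cine substitution, as known for α-stannyl acrylates and enones, while the neutral fluoride-free medium spares the silyl ethers.

Step 6
Reactants: 7 8-(3-oxobut-1-en-2-yl)flavone
Product: 8 7-benzyloxy-8-[3-(tert-butyldimethylsilyloxy)buta-1,3-dien-2-yl]-5-(triisopropylsilyloxy)-2-[4-(triisopropylsilyloxy)phenyl]chromen-4-one
Conditions: TBSOTf (1.3 equiv), Et3N (2.5 equiv), CH2Cl2, 0 °C; cold aq NaHCO3; Et3N-deactivated silica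
Reagents that add atoms: tert-butyldimethylsilyl triflate, CC(C)(C)[Si](C)(C)OS(=O)(=O)C(F)(F)F
Why: Soft enolisation and O-silylation of an enone whose only enolisable position is the methyl group gives the 2-siloxydiene, and any transient silylation of the flavone carbonyl reverts on work-up.

Step 7
Reactants: 9 2,4,6-trihydroxyacetophenone
Product: 11 5,7-dihydroxy-2-methylchromen-4-one (noreugenin), via 3-acetyl-5,7-diacetoxy-2-methylchromone 10 (not isolated)
Conditions: Ac2O, NaOAc, 175 °C; concentrate; aq Na2CO3, reflux; then aq HCl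
Reagents that add atoms: acetic anhydride, CC(=O)OC(C)=O
Why: The Kostanecki–Robinson reaction (O-acetylation, acyl transfer to the ketone methyl, cyclodehydration, C3 acetylation) is followed by carbonate hydrolysis, which removes the two acetate esters and, by retro-Claisen cleavage, the 3-acetyl group.

Step 8
Reactants: 11 noreugenin
Product: 12 2-methyl-5,7-bis(triisopropylsilyloxy)chromen-4-one
Conditions: TIPSOTf (2.5 equiv), 2,6-lutidine (3.5 equiv), CH2Cl2, 0 °C to rt
Reagents that add atoms: triisopropylsilyl triflate, CC(C)[Si](OS(=O)(=O)C(F)(F)F)(C(C)C)C(C)C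
Why: The same silyl triflate silylation as in step 2 caps the free 7-OH and the chelated 5-OH, and the weak base lutidine should not enolise the 2-methyl group irreversibly.

Step 9
Reactants: 12 bis-TIPS noreugenin
Product: 13 4-oxo-5,7-bis(triisopropylsilyloxy)chromene-2-carbaldehyde
Conditions: SeO2 (1.5 equiv), 1,4-dioxane, 100 °C
Reagents that add atoms: selenium dioxide, O=[Se]=O
Why: In this Riley oxidation the 2-methyl group is activated vinylogously by C4=O and is the only enolisable position, so SeO2 should take it to the aldehyde as known for 2-methylchromones.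

Step 10
Reactants: 13 chromone-2-carbaldehyde
Product: 14 2-ethynyl-5,7-bis(triisopropylsilyloxy)chromen-4-one
Conditions: TMSCHN2 (1.2 equiv), LDA (1.2 equiv), THF, −78 °C; add 13; −78 °C to rt; pH 7 buffer
Reagents that add atoms: trimethylsilyldiazomethane, C[Si](C)(C)C=[N+]=[N-]
Why: The Colvin rearrangement (addition to the aldehyde, Peterson-type loss of silanolate, loss of N2, 1,2-hydrogen shift) gives the terminal alkyne in an aprotic medium, which avoids the alcohol and base mixtures that would add to the activated enyne.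

Step 11
Reactants: 8 siloxydiene on flavone 2; 14 2-ethynylchromone
Product: 15 cyclohexa-1,4-diene form of ring B (double bonds C1'=C6' and C3'=C4', CH2 at C2' and C5'), with the 5,7-bis(triisopropylsilyloxy)chromon-2-yl group on C1', C8'' of the protected flavone 2 on C3' and OTBS on C4'
Conditions: 14 (1.5 equiv), BHT (cat.), PhMe, 120 °C, sealed tube
Reagents that add atoms: none
Why: This is a thermal Diels–Alder reaction of normal electron demand, concerted but asynchronous: the nucleophilic enol-ether terminus C5' of 8 bonds ahead to the terminal alkyne carbon C6' of 14, the vinylogous β-position of the chromone acceptor, while C2' closes onto C1'. The closest known reaction type is the cycloaddition of 2-siloxybutadienes with propiolates and ynones, which gives 1-siloxycyclohexa-1,4-dienes. Ring B, the only ring formed, closes as a six-membered carbocycle by suprafacial (4πs+2πs) addition of the s-cis diene across one π bond of the alkyne. No stereocentre arises, because every ring atom of the adduct is either CH2 or sp2. The selectivity needed is para orientation (chromone on C1' opposite OTBS on C4'), and it is secured by the siloxy group as the dominant donor, since the C8'' aryl group, flanked by OBn and O1'', stands perpendicular to the diene and cannot steer through conjugation. Site selectivity follows because the pyrone C2=C3 bonds are trisubstituted vinylogous esters and far poorer dienophiles than the terminal alkyne.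

Step 12
Reactants: 15 cyclohexa-1,4-diene adduct
Product: 16 protected biflavone with aromatic ring B (4'-OTBS; 5,7,5'',4'''-tetra-OTIPS; 7''-OBn)
Conditions: DDQ (1.1 equiv), PhMe, 0 °C to rt
Reagents that add atoms: none
Why: In this DDQ dehydrogenation, hydride abstraction from a doubly allylic CH2 gives a siloxy-stabilised cation that loses a proton, so ring B aromatises with the bulky TBS group still on O4', and benzyl and aryl silyl ethers are inert.

Step 13
Reactants: 16 protected biflavone
Product: 17 7''-hydroxy biflavone (4'-OTBS; 5,7,5'',4'''-tetra-OTIPS)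
Conditions: H2 (1 atm), Pd/C (10 wt %), EtOAc–THF, rt
Reagents that add atoms: none
Why: Catalytic hydrogenolysis cleaves the only benzyl ether, and in an aprotic solvent at one atmosphere the silyl ethers and the pyrone C2=C3 bonds should stay untouched.

Step 14
Reactants: 17 7''-hydroxy biflavone
Product: 18 7''-O-prenyl biflavone (4'-OTBS; 5,7,5'',4'''-tetra-OTIPS)
Conditions: prenol (1.5 equiv), PPh3 (1.5 equiv), DIAD (1.5 equiv), THF, 0 °C to rt
Reagents that add atoms: 3-methylbut-2-en-1-ol (prenol), CC(C)=CCO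
Why: In this Mitsunobu etherification the acidic 7''-OH is the only free hydroxyl group and attacks the primary carbon of the activated prenol (SN2), under neutral conditions that cannot desilylate the other phenols as carbonate bases might.

Step 15
Reactants: 18 7''-O-prenyl biflavone
Product: 19 target, 7''-O-prenylamentoflavone (CNP0152943.0)
Conditions: TBAF (6 equiv), AcOH (6 equiv), THF, 0 °C to rt
Reagents that add atoms: none
Why: Fluoride-induced desilylation buffered with acetic acid should cleave all five aryl silyl ethers in one operation, and neither the aryl prenyl ether nor the pyrone rings react with buffered fluoride.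

**Compound list**

1 | apigenin | O=c1cc(-c2ccc(O)cc2)oc2cc(O)cc(O)c12 | starting material
2 | 7-O-benzylapigenin | O=c1cc(-c2ccc(O)cc2)oc2cc(OCc3ccccc3)cc(O)c12 | intermediate
3 | 7-benzyloxy-5-(triisopropylsilyloxy)-2-[4-(triisopropylsilyloxy)phenyl]chromen-4-one | O=c1cc(-c2ccc(O[Si](C(C)C)(C(C)C)C(C)C)cc2)oc2cc(OCc3ccccc3)cc(O[Si](C(C)C)(C(C)C)C(C)C)c12 | intermediate
4 | 8-iodo derivative of 3 | O=c1cc(-c2ccc(O[Si](C(C)C)(C(C)C)C(C)C)cc2)oc2c(I)c(OCc3ccccc3)cc(O[Si](C(C)C)(C(C)C)C(C)C)c12 | intermediate
5 | but-3-yn-2-one | CC(=O)C#C | starting material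
6 | 3-(tributylstannyl)but-3-en-2-one | CC(=O)C(=C)[Sn](CCCC)(CCCC)CCCC | intermediate
7 | 7-benzyloxy-8-(3-oxobut-1-en-2-yl)-5-(triisopropylsilyloxy)-2-[4-(triisopropylsilyloxy)phenyl]chromen-4-one | CC(=O)C(=C)c1c(OCc2ccccc2)cc(O[Si](C(C)C)(C(C)C)C(C)C)c2c(=O)cc(-c3ccc(O[Si](C(C)C)(C(C)C)C(C)C)cc3)oc12 | intermediate
8 | 7-benzyloxy-8-[3-(tert-butyldimethylsilyloxy)buta-1,3-dien-2-yl]-5-(triisopropylsilyloxy)-2-[4-(triisopropylsilyloxy)phenyl]chromen-4-one | C=C(O[Si](C)(C)C(C)(C)C)C(=C)c1c(OCc2ccccc2)cc(O[Si](C(C)C)(C(C)C)C(C)C)c2c(=O)cc(-c3ccc(O[Si](C(C)C)(C(C)C)C(C)C)cc3)oc12 | intermediate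
9 | 2,4,6-trihydroxyacetophenone | CC(=O)c1c(O)cc(O)cc1O | starting material
10 | 3-acetyl-5,7-diacetoxy-2-methylchromone | CC(=O)Oc1cc(OC(C)=O)c2c(=O)c(C(C)=O)c(C)oc2c1 | intermediate
11 | 5,7-dihydroxy-2-methylchromen-4-one (noreugenin) | Cc1cc(=O)c2c(O)cc(O)cc2o1 | intermediate
12 | 2-methyl-5,7-bis(triisopropylsilyloxy)chromen-4-one | Cc1cc(=O)c2c(O[Si](C(C)C)(C(C)C)C(C)C)cc(O[Si](C(C)C)(C(C)C)C(C)C)cc2o1 | intermediate
13 | 4-oxo-5,7-bis(triisopropylsilyloxy)chromene-2-carbaldehyde | O=Cc1cc(=O)c2c(O[Si](C(C)C)(C(C)C)C(C)C)cc(O[Si](C(C)C)(C(C)C)C(C)C)cc2o1 | intermediate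
14 | 2-ethynyl-5,7-bis(triisopropylsilyloxy)chromen-4-one | C#Cc1cc(=O)c2c(O[Si](C(C)C)(C(C)C)C(C)C)cc(O[Si](C(C)C)(C(C)C)C(C)C)cc2o1 | intermediate
15 | Diels–Alder adduct, ring B as cyclohexa-1,4-diene | CC(C)(C)[Si](C)(C)OC1=C(c2c(OCc3ccccc3)cc(O[Si](C(C)C)(C(C)C)C(C)C)c3c(=O)cc(-c4ccc(O[Si](C(C)C)(C(C)C)C(C)C)cc4)oc23)CC(c2cc(=O)c3c(O[Si](C(C)C)(C(C)C)C(C)C)cc(O[Si](C(C)C)(C(C)C)C(C)C)cc3o2)=CC1 | intermediate
16 | protected biflavone, ring B aromatic, 7''-OBn | CC(C)(C)[Si](C)(C)Oc1ccc(-c2cc(=O)c3c(O[Si](C(C)C)(C(C)C)C(C)C)cc(O[Si](C(C)C)(C(C)C)C(C)C)cc3o2)cc1-c1c(OCc2ccccc2)cc(O[Si](C(C)C)(C(C)C)C(C)C)c2c(=O)cc(-c3ccc(O[Si](C(C)C)(C(C)C)C(C)C)cc3)oc12 | intermediate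
17 | 7''-hydroxy biflavone | CC(C)(C)[Si](C)(C)Oc1ccc(-c2cc(=O)c3c(O[Si](C(C)C)(C(C)C)C(C)C)cc(O[Si](C(C)C)(C(C)C)C(C)C)cc3o2)cc1-c1c(O)cc(O[Si](C(C)C)(C(C)C)C(C)C)c2c(=O)cc(-c3ccc(O[Si](C(C)C)(C(C)C)C(C)C)cc3)oc12 | intermediate
18 | 7''-O-prenyl biflavone, five silyl ethers | CC(C)(C)[Si](C)(C)Oc1ccc(-c2cc(=O)c3c(O[Si](C(C)C)(C(C)C)C(C)C)cc(O[Si](C(C)C)(C(C)C)C(C)C)cc3o2)cc1-c1c(OCC=C(C)C)cc(O[Si](C(C)C)(C(C)C)C(C)C)c2c(=O)cc(-c3ccc(O[Si](C(C)C)(C(C)C)C(C)C)cc3)oc12 | intermediate
19 | 7''-O-prenylamentoflavone (CNP0152943.0) | CC(C)=CCOc1cc(O)c2c(=O)cc(-c3ccc(O)cc3)oc2c1-c1cc(-c2cc(=O)c3c(O)cc(O)cc3o2)ccc1O | target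

**Total step count:** 15. **Longest linear sequence:** 10 steps (1, 2, 3, 5, 6, 11, 12, 13, 14, 15).

**Steps most likely to fail**

Step 11. The vinylogous acceptor may polarise the alkyne too weakly. Cycloaddition would then be slower than thermal decay of the silyl dienol ether, and para orientation could erode. The fallback sets out from 9 and 8 and comes back at 16. It puts an ester directly on the alkyne and builds ring C of flavone 1 afterwards.
- Bis-silylation of 9 (TIPSCl, imidazole, DMF) leaves the chelated hydroxyl free and gives 1-[2-hydroxy-4,6-bis(triisopropylsilyloxy)phenyl]ethanone F1.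
- Steglich esterification with propiolic acid (DCC, CH2Cl2, −20 °C) gives 2-acetyl-3,5-bis(triisopropylsilyloxy)phenyl propiolate F2.
- Diels–Alder reaction of 8 with F2 (PhMe, 100 °C), the classical pairing of a 2-siloxydiene with a propiolate, gives the cyclohexa-1,4-diene carboxylate F3.
- DDQ gives the aryl benzoate F4.
- Baker–Venkataraman rearrangement (LiHMDS, THF, −78 to 0 °C) gives the 1,3-diketone F5.
- Cyclodehydration (cat. p-TsOH, PhMe, 60 °C) closes ring C and delivers 16.

Step 5. Transmetalation at the palladium centre on doubly ortho-flanked C8 may be slow, which leaves room for protodestannylation, cine substitution or polymerisation of the stannyl enone. The fallback sets out from 4 and comes back at 7. It builds the side chain in two stages without a vinylstannane.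
- α-Arylation of the tin enolate of acetone, made in the flask from isopropenyl acetate and Bu3SnOMe (PdCl2[P(o-tolyl)3]2 cat., PhMe, 100 °C), gives the 8-(2-oxopropyl)flavone F6.
- Mannich-type α-methylenation at the more acidic benzylic carbon (paraformaldehyde, diisopropylammonium trifluoroacetate, THF, reflux) gives 7.

Step 10. The lithiated diazo reagent or the released silanolate may attack the pyrone or the activated alkyne of the product, with ring opening and loss of material. The fallback sets out from 13 and comes back at 14. It replaces the carbene rearrangement by olefination and elimination.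
- Wittig bromomethylenation ((bromomethyl)triphenylphosphonium bromide, NaHMDS, THF, −78 °C) should favour (Z)-2-(2-bromovinyl)-5,7-bis(triisopropylsilyloxy)chromen-4-one F7.
- In F7 the vinylic hydrogen next to the chromone is acidified and lies anti to bromine, so DBU (CH2Cl2, rt) should effect E2 dehydrobromination to 14.

**Further compounds**

F1 | step 11 | 1-[2-hydroxy-4,6-bis(triisopropylsilyloxy)phenyl]ethanone | CC(=O)c1c(O)cc(O[Si](C(C)C)(C(C)C)C(C)C)cc1O[Si](C(C)C)(C(C)C)C(C)C
F2 | step 11 | 2-acetyl-3,5-bis(triisopropylsilyloxy)phenyl propiolate | C#CC(=O)Oc1cc(O[Si](C(C)C)(C(C)C)C(C)C)cc(O[Si](C(C)C)(C(C)C)C(C)C)c1C(C)=O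
F3 | step 11 | cyclohexa-1,4-diene carboxylate from 8 and F2 | CC(C)(C)[Si](C)(C)OC1=C(c2c(OCc3ccccc3)cc(O[Si](C(C)C)(C(C)C)C(C)C)c3c(=O)cc(-c4ccc(O[Si](C(C)C)(C(C)C)C(C)C)cc4)oc23)CC(C(=O)Oc2cc(O[Si](C(C)C)(C(C)C)C(C)C)cc(O[Si](C(C)C)(C(C)C)C(C)C)c2C(C)=O)=CC1
F4 | step 11 | aryl 4-(tert-butyldimethylsilyloxy)-3-(flavon-8-yl)benzoate | CC(C)(C)[Si](C)(C)Oc1ccc(C(=O)Oc2cc(O[Si](C(C)C)(C(C)C)C(C)C)cc(O[Si](C(C)C)(C(C)C)C(C)C)c2C(C)=O)cc1-c1c(OCc2ccccc2)cc(O[Si](C(C)C)(C(C)C)C(C)C)c2c(=O)cc(-c3ccc(O[Si](C(C)C)(C(C)C)C(C)C)cc3)oc12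
F5 | step 11 | 1,3-diketone precursor of ring C of flavone 1 | CC(C)(C)[Si](C)(C)Oc1ccc(C(=O)CC(=O)c2c(O)cc(O[Si](C(C)C)(C(C)C)C(C)C)cc2O[Si](C(C)C)(C(C)C)C(C)C)cc1-c1c(OCc2ccccc2)cc(O[Si](C(C)C)(C(C)C)C(C)C)c2c(=O)cc(-c3ccc(O[Si](C(C)C)(C(C)C)C(C)C)cc3)oc12
F6 | step 5 | 7-benzyloxy-8-(2-oxopropyl)-5-(triisopropylsilyloxy)-2-[4-(triisopropylsilyloxy)phenyl]chromen-4-one | CC(=O)Cc1c(OCc2ccccc2)cc(O[Si](C(C)C)(C(C)C)C(C)C)c2c(=O)cc(-c3ccc(O[Si](C(C)C)(C(C)C)C(C)C)cc3)oc12
F7 | step 10 | (Z)-2-(2-bromovinyl)-5,7-bis(triisopropylsilyloxy)chromen-4-one | Br/C=C\c1cc(=O)c2c(O[Si](C(C)C)(C(C)C)C(C)C)cc(O[Si](C(C)C)(C(C)C)C(C)C)cc2o1
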